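The runs were computed from invented constants, and the scatter is random.

Target in the teal flask fades ever more slowly, and I look for the one concentration behind that slowness.

| setting | teal | red | flask |
|---|---|---|---|
| starting material | 2 mM | 2 mM | 2.0 mM |
| second substrate | 2 mM | 2 mM | 2.00 mM |
| partner | 2.2 mM | 2.2 mM | 2.20 mM |
| free catalyst | 0.30 mM | 0.30 mM | 0.30 mM |
| temperature | 100 °C | 106 °C | 100 °C |
| remark | the very flask that is asked about, followed so far | run made earlier |  |
| time |  |  | 30 min |

| run | time / min | target / % | starting material / % |
|---|---|---|---|
| teal | 2.00 | 37.3 | 36.7 |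
| teal | 3.00 | 33.6 | 31.3 |
| teal | 4.00 | 29.8 | 26.5 |
| teal | 6.00 | 24.1 | 21.3 |
| teal | 10.0 | 18.6 | 15.8 |
| teal | 15.0 | 13.6 | 11.4 |
| teal | 25.0 | 9.4 | 7.2 |
| red | 2.00 | 31.9 | 35.5 |
| red | 3.00 | 27.2 | 30.4 |
| red | 4.00 | 23.0 | 26.0 |
| red | 6.00 | 17.8 | 20.8 |
| red | 10.0 | 12.0 | 15.3 |
| red | 15.0 | 7.9 | 11.4 |
| red | 25.0 | 4.3 | 8.2 |

(readings scatter by 0.3 percentage points)
- Saturday's: at 30 min add free catalyst, 100 % of the amount charged, then wait 1.0 h
- Tuesday's: at 30 min raise the temperature by 25 K, then wait 1.0 h
- Friday's: change nothing and wait 1.0 h more
- Thursday's: at 30 min add partner, 100 % of the amount charged, then wait 1.0 h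
- in percentages every species weighs as the starting material in it: one side product counts as two
- for target the idle complex is counted in
- additions bring no volume worth counting
- the earlier runs were read with a standard deviation of 0.3 percentage points
- steps under discussion: second substrate + free catalyst <-> catalyst intermediate B; starting material + free catalyst <-> catalyst intermediate A; 2 free catalyst <-> resting dimer; free catalyst + target <-> idle complex; partner + catalyst intermediate A -> free catalyst + target; starting material + target -> side product; partner + catalyst intermediate B -> free catalyst + second product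
- target, in percent of the starting material first charged, at 30 min
- which option adds most target ("none" when 2 percentage points or less is all one gets) (Saturday's / Tuesday's / Friday's / Thursday's / none)
- target present, in percent of the starting material first charged, after Saturday's
- target present, in percent of the starting material first charged, after Thursday's

1. In the teal flask the gap, target minus starting material, reads 2.8 percentage points at 10.0 min and 2.2 points at 25.0 min, while target falls from 18.6 % to 9.4 %. So I read the two as leaving in pairs, as side product, and take no new target as forming.

2. Then target's time constant is 1/(k[starting material]), with [starting material] as a fraction of the charge. Here k is the pairing constant, target's fractional loss rate per unit of [starting material].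

3. I step from 25.0 min to 30 min, and three inputs enter. An error in the target reading passes on at 86.7 % of its size, so this one matters. A tenth off in k moves the answer by 0.12 points. The starting-material reading enters likewise, with 0.3 points on 7.2 %.

4. From the readings, k = 0.396 min⁻¹. The time constant is then 35.1 min, and my target at 30 min is 8.15 %.

5. Target over starting material grows at k times the gap, to 2.30 after the further hour. That leaves 3.89 % of target, my figure for Saturday's. The red run reads lower at 25.0 min, 4.3 %, so I expect no gain from heat. Thursday's turns the remaining starting material into target, giving 14.1 %, and it is my choice.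

The forecast gives 8.2 %, Thursday's, 5.2 % and 13.8 %, reasoning that “the partner is exhausted”.

The simulation gives 8.45 %, Thursday's with 5.3 points, 4.18 % and 13.7 %.

    second substrate + free catalyst ⇌ catalyst intermediate B (K = 53000 L mol⁻¹, k = 280 L mol⁻¹ s⁻¹, Ea = 55.0 kJ mol⁻¹, ΔH = −5.00 kJ mol⁻¹)
    starting material + free catalyst ⇌ catalyst intermediate A (K = 820 L mol⁻¹, k = 520 L mol⁻¹ s⁻¹, Ea = 45.0 kJ mol⁻¹, ΔH = −45.0 kJ mol⁻¹)
    2 free catalyst ⇌ resting dimer, settled at all times (K = 35000 L mol⁻¹, ΔH = −34.0 kJ mol⁻¹)
    free catalyst + target ⇌ idle complex (K = 1300 L mol⁻¹, k = 40.0 L mol⁻¹ s⁻¹, Ea = 42.0 kJ mol⁻¹, ΔH = 6.00 kJ mol⁻¹)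
    partner + catalyst intermediate A → free catalyst + target (k = 500 L mol⁻¹ s⁻¹, Ea = 47.0 kJ mol⁻¹)
    starting material + target → side product (k = 3.50 L mol⁻¹ s⁻¹, Ea = 59.0 kJ mol⁻¹)
    partner + catalyst intermediate B → free catalyst + second product (k = 85.0 L mol⁻¹ s⁻¹, Ea = 37.0 kJ mol⁻¹)
    (constants at 100 °C)

Partner, the limiting reagent, stands at 0 % at 30.0 min, and my k, read from the teal readings, gives target an estimated time constant of 43.9 min there. Thursday's gain rests in part on second substrate holding the catalyst: the run without that binding, both ways, gains 0 points by Thursday's, against 5.3 points in the flask.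

With 1.3 mM of partner, the neighbour holds 41 % of starting material at 30 min, so I treat its loss of target as pseudo-first-order, and my k, read from the teal readings, gives an estimated time constant of 6.20 min, shorter than 30 min. Its computed target is 0.115 %.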